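| flask | Q | G | remark | time |
|---|---|---|---|---|
| blue | 0.025 M | 0.050 M | run made earlier |  |
| ochre | 0.038 M | 0.050 M | run made earlier |  |
| larch | 0.050 M | 0.0500 M |  | 25 h |
| elm | 0.050 M | 0.0500 M |  | 30 h |

| run | time / h | E / % | Q / % | Z / % | D / % |
|---|---|---|---|---|---|
| blue | 1.50 | 0.2 | 93.3 | 0.2 | 0 |
| blue | 5.00 | 1.5 | 79.1 | 0.5 | 0.3 |
| blue | 8.00 | 2.0 | 68.8 | 0.7 | 0.3 |
| blue | 15.0 | 3.4 | 50.6 | 1.9 | 0.6 |
| blue | 20.0 | 4.1 | 42.1 | 2.3 | 0.8 |
| blue | 25.0 | 4.4 | 34.6 | 3.8 | 0.4 |
| ochre | 4.00 | 1.6 | 82.5 | 0.1 | 1.0 |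
| ochre | 8.00 | 3.0 | 68.7 | 1.1 | 0.7 |
| ochre | 12.0 | 3.7 | 57.0 | 1.6 | 0.2 |
| ochre | 15.0 | 3.7 | 50.2 | 1.9 | 1.2 |
| ochre | 20.0 | 4.7 | 40.9 | 3.0 | 0.9 |
| ochre | 25.0 | 4.9 | 34.2 | 3.5 | 1.5 |

(readings scatter by 0.3 percentage points)

- percent here means Q units held: one D counts as two
- a reading of Q is of its free form alone

* which of these there is most of at the end, counted by the Q in it, larch (Q / E / D / Z)
* which of these there is most of at the end, counted by the Q in it, elm (Q / E / D / Z)
* the largest of these amounts at the end, in percent of the Q charged, larch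
* the largest of these amounts at the end, in percent of the Q charged, elm

The constants of this flask were not given, so I read one from the runs: the decade slope, 0.0166 h⁻¹, averaged over blue and ochre from 15.0 h to 25.0 h. I treated it as a pseudo-first-order constant in common logarithms: the drop in the common logarithm of free Q per hour.

I turned the charge of Q first. A loss of Q by pairs steepens with charge, and ochre had 1.52 times the charge of blue, yet by 25.0 h blue had fallen 0.461 decades and ochre 0.466. So I gave larch the mean of those logarithms, 34.4%.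

Time came next. Over the first 15.0 h the slope read 0.0198 h⁻¹, so it was easing, and I carried the later value. The extra hours of elm add 0.0829 decades, which gave 28.4%.

G I could not turn, because blue and ochre were both charged with 0.050 M, as larch and elm are, so I carried the slope read at that charge. Among the other forms in ochre at 25.0 h, E read highest, at 4.9%, far below Q, so I named Q in both flasks.

The forecast also named Q for larch and Q for elm, at 34.5% and 28%, holding that “free Q remains the largest listed form”, and for elm it stood lower than mine. Larch gave Q at 33.5%, and elm gave Q at 28.3%.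

    Q + G + E → 2 E (k = 0.520 M⁻² min⁻¹)
    Q + G → E (k = 0.00150 M⁻¹ min⁻¹)
    Q ⇌ L (K = 4.50, k = 7.30 × 10⁻⁴ min⁻¹)
    Q + E → D (k = 0.00720 M⁻¹ min⁻¹)
    E ⇌ Z (K = 1.20, k = 0.00160 min⁻¹)

From larch to elm the decade slope was 0.0147 h⁻¹, less than mine. At the start of elm, Q went to L at 9.7 times the rate at which it went with G to E, counting the forward rate of the reversible step. A neighbouring flask is elm with 0.20 M of G. Over the same 30 h its slope averaged 0.0438 h⁻¹, against 0.0183 h⁻¹ for elm, and it ended with 4.85% of its Q free.

(All runs were computed for substances that don't exist.)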